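**Retrosynthetic overview**
1. Target ⇒ (desilylation; C4–C5 oxirane from a 4Z olefin by anti-bromohydrin formation and closure; C8 ester) ⇒ bicyclic (4Z)-13-acetoxy-8-hydroxy-1-oxogermacra-4,7(11)-dien-12,6-olide.
2. Key disconnection C4=C5: ring-closing metathesis of an acyclic diene (isopropenyl at C4, vinyl on C6). Enabling feature: the oxirane is cis-fused to the ten-membered ring (C3 and C6 on the same side of C4–C5), so it is the oxide of a Z-cyclodecene; C7 is a trigonal atom of the planar butenolide ring (O–C12–C11=C7–C6), from which the C6 and C8 arms leave side by side.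
3. Diene ⇒ C7–C8 by Ni/Cr coupling of (5R)-3-bromo-4-iodo-5-vinylbutenolide with a γ-keto aldehyde (C8–C10, C1–C4, C14, C15), then C13 by Stille hydroxymethylation at C11.
4. Butenolide ⇐ acrolein + methyl propiolate (C6 by asymmetric alkynylation, then bis-stannylation/lactonisation); keto aldehyde ⇐ (R)-α-methyl-γ-butyrolactone (C10) + a homoallyl Grignard reagent.
5. Ring order: butenolide (step 4), ten-membered carbocycle (step 9), oxirane (step 13).

Key step: step 9

Remark: locants follow germacrane numbering (ring C1–C10; C1 ketone, C4/C5 oxirane carbons, C6 lactone O–CH, C7=C11 butenolide olefin, C12 lactone C=O, C13 CH2OAc, C14 methyl on C10, C15 methyl on C4).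
Remark: (R)-α-methyl-γ-butyrolactone 1 is taken as a purchasable building block; the chiral oxazoline–sulfonamide ligand of step 6 is a known ligand made separately.

**Step 1**
Reactants: 1 (R)-α-methyl-γ-butyrolactone; 2 4-bromo-2-methylbut-1-ene
Product: 4 (3R)-1-hydroxy-3,7-dimethyloct-7-en-4-one, via homoallyl Grignard reagent 3 (not isolated)
Conditions: Mg, THF, rt; then 1, THF, −78 °C; aqueous work-up
Reagents that add atoms: none
Why: Grignard addition to a γ-lactone: at −78 °C the tetrahedral magnesium alkoxide does not collapse, so a single homoallyl unit (C2–C4, C15) is added and the hydroxy ketone is released only on work-up; C10 is carried over unchanged from 1 because addition is faster than enolisation at this temperature.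

**Step 2**
Reactants: 4 (3R)-1-hydroxy-3,7-dimethyloct-7-en-4-one
Product: 5 (3R)-3,7-dimethyl-4-oxooct-7-enal
Conditions: TEMPO (cat.), PhI(OAc)2, CH2Cl2, rt
Reagents that add atoms: none
Why: TEMPO/PhI(OAc)2 oxidation of the primary alcohol (oxoammonium mechanism) stops at the aldehyde and leaves ketone, olefin and the α-stereocentre C10 alone under these base-free conditions.

**Step 3**
Reactants: 6 acrolein; 7 methyl propiolate
Product: 8 methyl (4R)-4-hydroxyhex-5-en-2-ynoate
Conditions: ProPhenol (cat., the enantiomer directing Si-face addition), Me2Zn, toluene, 0 °C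
Reagents that add atoms: none
Why: Zn–ProPhenol-catalysed asymmetric alkynylation of an enal: the dinuclear zinc catalyst delivers the zinc acetylide of 7 to the Si face of acrolein and so sets C6 (R descriptor here, the spatial arrangement of C6 in the target) by reagent control.

**Step 4**
Reactants: 8 methyl (4R)-4-hydroxyhex-5-en-2-ynoate
Product: 10 (5R)-5-ethenyl-3,4-bis(trimethylstannyl)furan-2(5H)-one, via bis-stannyl hydroxy ester 9 (not isolated)
Conditions: Me3SnSnMe3, Pd(PPh3)4 (cat.), THF, 65 °C; then PPTS (cat.), rt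
Reagents that add atoms: hexamethylditin, C[Sn](C)(C)[Sn](C)(C)C
Why: Pd(0)-catalysed syn-bis-stannylation of an alkynoate gives the Z adduct in which the carbinol carbon and the ester are cis, so the γ-hydroxy ester lactonises to the butenolide with loss of methanol; C6 is not touched.

**Step 5**
Reactants: 10 (5R)-5-ethenyl-3,4-bis(trimethylstannyl)furan-2(5H)-one
Product: 12 (5R)-3-bromo-5-ethenyl-4-iodofuran-2(5H)-one, via bromo stannane 11 (not isolated)
Conditions: NBS (1.0 equiv), CH2Cl2, −78 → 0 °C; then I2, 0 °C → rt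
Reagents that add atoms: N-bromosuccinimide, O=C1CCC(=O)N1Br; iodine, II
Why: Two consecutive ipso halodestannylations: the first electrophile should attack the α-carbon (C11), because this puts the developing positive charge at the β-carbon, away from the carbonyl and β to the remaining tin, and iodine then replaces the stannyl group at C7, so the more reactive halide ends up at the carbon that must couple.

**Step 6**
Reactants: 5 (3R)-3,7-dimethyl-4-oxooct-7-enal; 12 (5R)-3-bromo-5-ethenyl-4-iodofuran-2(5H)-one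
Product: 13 (5R)-3-bromo-5-ethenyl-4-[(1S,3R)-1-hydroxy-3,7-dimethyl-4-oxooct-7-en-1-yl]furan-2(5H)-one
Conditions: CrCl2, chiral oxazoline–sulfonamide ligand, Et3N, NiCl2·(2,9-dimethylphenanthroline) (cat.), THF, rt; aqueous work-up
Reagents that add atoms: none
Why: Asymmetric Nozaki–Hiyama–Kishi coupling: Ni(0) inserts into the C–I bond in preference to C–Br, the alkenylchromium(III) species adds to the aldehyde and not to the ketone, and the chiral sulfonamide ligand on chromium directs Re-face addition to set C8 (S) independently of the remote C10.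

**Step 7**
Reactants: 13 (5R)-3-bromo-5-ethenyl-4-[(1S,3R)-1-hydroxy-3,7-dimethyl-4-oxooct-7-en-1-yl]furan-2(5H)-one
Product: 14 (5R)-5-ethenyl-4-[(1S,3R)-1-hydroxy-3,7-dimethyl-4-oxooct-7-en-1-yl]-3-(hydroxymethyl)furan-2(5H)-one
Conditions: Bu3SnCH2OH, Pd(PPh3)4 (cat.), 1,4-dioxane, 90 °C
Reagents that add atoms: (tributylstannyl)methanol, OC[Sn](CCCC)(CCCC)CCCC
Why: Stille cross-coupling of the α-bromo butenolide with (tributylstannyl)methanol transfers the hydroxymethyl group (C13) to C11; no stereocentre is involved and the free alcohol, ketone and olefins are tolerated by Pd(0).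

**Step 8**
Reactants: 14 (5R)-5-ethenyl-4-[(1S,3R)-1-hydroxy-3,7-dimethyl-4-oxooct-7-en-1-yl]-3-(hydroxymethyl)furan-2(5H)-one
Product: 15 {(5R)-5-ethenyl-4-[(1S,3R)-1-hydroxy-3,7-dimethyl-4-oxooct-7-en-1-yl]-2-oxo-2,5-dihydrofuran-3-yl}methyl acetate
Conditions: Ac2O (1.05 equiv), 2,4,6-collidine, CH2Cl2, −40 → 0 °C
Reagents that add atoms: acetic anhydride, CC(=O)OC(C)=O
Why: Chemoselective acylation: the unhindered primary allylic C13 hydroxyl reacts with one equivalent of acetic anhydride at low temperature while the secondary C8 hydroxyl, flanked by the tetrasubstituted olefin, stays free.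

**Step 9**
Reactants: 15 {(5R)-5-ethenyl-4-[(1S,3R)-1-hydroxy-3,7-dimethyl-4-oxooct-7-en-1-yl]-2-oxo-2,5-dihydrofuran-3-yl}methyl acetate
Product: 16 (4Z,6R,8S,10R)-13-acetoxy-8-hydroxy-1-oxogermacra-4,7(11)-dien-12,6-olide
Conditions: Hoveyda–Grubbs II (10 mol%), 1,4-benzoquinone (cat.), toluene (1 mM), 80 °C, Ar purge
Reagents that add atoms: none
Why: The ruthenium alkylidene first forms at the monosubstituted C5 vinyl group and then undergoes intramolecular [2+2] cycloaddition/cycloreversion with the 1,1-disubstituted C4 isopropenyl group, releasing ethylene and forming the C4=C5 bond. The closest known reaction type is ring-closing metathesis to trisubstituted Z olefins in nine- and ten-membered rings of germacranolide- and furanoheliangolide-type lactones. The step closes one ring, the ten-membered carbocycle C1–C10, by macrocyclising olefin metathesis of a 1,11-diene; the butenolide is already in place. No stereocentre is created; the Z geometry (C3 and C6 cis) should follow from ring strain, since a trisubstituted E double bond is much more strained in a ten-membered ring that also holds three further sp2 ring atoms, and C6, C8 and C10 are untouched. The selectivity needed is ring closure over oligomerisation and over double-bond migration. It is secured by high dilution, by the trigonal C7 of the planar butenolide that holds the C6 vinyl arm and the C8 chain side by side, by the reversible C1/C8 hemiketal that folds the chain, by the benzoquinone additive, and by the inertness of the only other olefin, the tetrasubstituted C7=C11 (the acrylate is introduced later).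

**Step 10**
Reactants: 17 ethyl 2-(hydroxymethyl)acrylate
Product: 18 ethyl 2-{[(tert-butyldimethylsilyl)oxy]methyl}acrylate
Conditions: TBSCl, imidazole, CH2Cl2, 0 °C → rt
Reagents that add atoms: tert-butyldimethylsilyl chloride, CC(C)(C)[Si](C)(C)Cl
Why: Standard silylation of a primary alcohol (imidazole-activated TBSCl) masks the hydroxyl of the side-chain acid so that it cannot self-acylate in step 12.

**Step 11**
Reactants: 18 ethyl 2-{[(tert-butyldimethylsilyl)oxy]methyl}acrylate
Product: 19 2-{[(tert-butyldimethylsilyl)oxy]methyl}acrylic acid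
Conditions: LiOH, THF/H2O, 0 °C → rt; then 1 M HCl to pH 4
Reagents that add atoms: lithium hydroxide, [Li+].[OH-]
Why: Saponification of the ethyl ester with LiOH at 0 °C (BAc2) leaves the TBS ether intact, and the hindered 2-substituted acrylate undergoes acyl substitution rather than conjugate addition.

**Step 12**
Reactants: 16 (4Z,6R,8S,10R)-13-acetoxy-8-hydroxy-1-oxogermacra-4,7(11)-dien-12,6-olide; 19 2-{[(tert-butyldimethylsilyl)oxy]methyl}acrylic acid
Product: 20 (4Z,6R,8S,10R)-13-acetoxy-8-{2-[(tert-butyldimethylsilyloxy)methyl]acryloyloxy}-1-oxogermacra-4,7(11)-dien-12,6-olide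
Conditions: DCC, DMAP (cat.), CH2Cl2, 0 °C → rt
Reagents that add atoms: none
Why: Steglich esterification (DCC activation, DMAP acyl transfer) acylates C8–OH with retention since the C8–O bond is not broken, and it is placed before step 13 so that this hydroxyl cannot capture the bromonium ion transannularly.

**Step 13**
Reactants: 20 (4Z,6R,8S,10R)-13-acetoxy-8-{2-[(tert-butyldimethylsilyloxy)methyl]acryloyloxy}-1-oxogermacra-4,7(11)-dien-12,6-olide
Product: 22 (4R,5S,6S,8S,10R)-13-acetoxy-4,5-epoxy-8-{2-[(tert-butyldimethylsilyloxy)methyl]acryloyloxy}-1-oxogermacr-7(11)-en-12,6-olide, via bromohydrin 21 (not isolated)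
Conditions: NBS, THF/H2O (4:1), 0 °C; then Ag2O, CH2Cl2, rt, dark
Reagents that add atoms: water, O
Why: Halohydrin route to the epoxide: Br+ adds reversibly to the C4=C5 bond on its exposed face (the face of the lactone oxygen, H6 lying in the olefin plane), water or the transannular C1 carbonyl oxygen opens the bromonium ion at the tertiary C4 from the inner face (anti, Markovnikov), and Ag2O-assisted SN2 closure with inversion at C5 places the oxirane oxygen on the Re,Re face (anti to the lactone oxygen), which sets C4 (R) and C5 (S) relative to C6 while the electron-poor butenolide and acrylate olefins do not react.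

**Step 14**
Reactants: 22 (4R,5S,6S,8S,10R)-13-acetoxy-4,5-epoxy-8-{2-[(tert-butyldimethylsilyloxy)methyl]acryloyloxy}-1-oxogermacr-7(11)-en-12,6-olide
Product: 23 (4R,5S,6S,8S,10R)-13-acetoxy-4,5-epoxy-8-[2-(hydroxymethyl)acryloyloxy]-1-oxogermacr-7(11)-en-12,6-olide (CNP0258719.1)
Conditions: HF·pyridine, pyridine, THF, 0 °C
Reagents that add atoms: none
Why: Fluoride-mediated desilylation with pyridine-buffered HF·pyridine cleaves only the primary TBS ether and leaves the trisubstituted epoxide, both esters, the lactone and all five stereocentres unchanged.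

**Compound list**
1 | (R)-α-methyl-γ-butyrolactone | C[C@@H]1CCOC1=O | starting material
2 | 4-bromo-2-methylbut-1-ene | CC(=C)CCBr | starting material
3 | (3-methylbut-3-en-1-yl)magnesium bromide | CC(=C)CC[Mg]Br | intermediate
4 | (3R)-1-hydroxy-3,7-dimethyloct-7-en-4-one | OCC[C@@H](C)C(=O)CCC(C)=C | intermediate
5 | (3R)-3,7-dimethyl-4-oxooct-7-enal | O=CC[C@@H](C)C(=O)CCC(C)=C | intermediate
6 | acrolein | C=CC=O | starting material
7 | methyl propiolate | C#CC(=O)OC | starting material
8 | methyl (4R)-4-hydroxyhex-5-en-2-ynoate | C=C[C@@H](O)C#CC(=O)OC | intermediate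
9 | methyl (2Z,4R)-4-hydroxy-2,3-bis(trimethylstannyl)hexa-2,5-dienoate | C=C[C@@H](O)/C([Sn](C)(C)C)=C(/[Sn](C)(C)C)C(=O)OC | intermediate
10 | (5R)-5-ethenyl-3,4-bis(trimethylstannyl)furan-2(5H)-one | C=C[C@H]1OC(=O)C([Sn](C)(C)C)=C1[Sn](C)(C)C | intermediate
11 | (5R)-3-bromo-5-ethenyl-4-(trimethylstannyl)furan-2(5H)-one | C=C[C@H]1OC(=O)C(Br)=C1[Sn](C)(C)C | intermediate
12 | (5R)-3-bromo-5-ethenyl-4-iodofuran-2(5H)-one | C=C[C@H]1OC(=O)C(Br)=C1I | intermediate
13 | (5R)-3-bromo-5-ethenyl-4-[(1S,3R)-1-hydroxy-3,7-dimethyl-4-oxooct-7-en-1-yl]furan-2(5H)-one | C=C[C@H]1OC(=O)C(Br)=C1[C@@H](O)C[C@@H](C)C(=O)CCC(C)=C | intermediate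
14 | (5R)-5-ethenyl-4-[(1S,3R)-1-hydroxy-3,7-dimethyl-4-oxooct-7-en-1-yl]-3-(hydroxymethyl)furan-2(5H)-one | C=C[C@H]1OC(=O)C(CO)=C1[C@@H](O)C[C@@H](C)C(=O)CCC(C)=C | intermediate
15 | {(5R)-5-ethenyl-4-[(1S,3R)-1-hydroxy-3,7-dimethyl-4-oxooct-7-en-1-yl]-2-oxo-2,5-dihydrofuran-3-yl}methyl acetate | C=C[C@H]1OC(=O)C(COC(C)=O)=C1[C@@H](O)C[C@@H](C)C(=O)CCC(C)=C | intermediate
16 | (4Z,6R,8S,10R)-13-acetoxy-8-hydroxy-1-oxogermacra-4,7(11)-dien-12,6-olide | O[C@H]1C[C@@H](C)C(=O)CC/C(C)=C\[C@H]2OC(=O)C(COC(C)=O)=C12 | intermediate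
17 | ethyl 2-(hydroxymethyl)acrylate | C=C(CO)C(=O)OCC | starting material
18 | ethyl 2-{[(tert-butyldimethylsilyl)oxy]methyl}acrylate | C=C(CO[Si](C)(C)C(C)(C)C)C(=O)OCC | intermediate
19 | 2-{[(tert-butyldimethylsilyl)oxy]methyl}acrylic acid | C=C(CO[Si](C)(C)C(C)(C)C)C(=O)O | intermediate
20 | (4Z,6R,8S,10R)-13-acetoxy-8-{2-[(tert-butyldimethylsilyloxy)methyl]acryloyloxy}-1-oxogermacra-4,7(11)-dien-12,6-olide | C=C(CO[Si](C)(C)C(C)(C)C)C(=O)O[C@H]1C[C@@H](C)C(=O)CC/C(C)=C\[C@H]2OC(=O)C(COC(C)=O)=C12 | intermediate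
21 | (4R,5R,6S,8S,10R)-13-acetoxy-5-bromo-4-hydroxy-8-{2-[(tert-butyldimethylsilyloxy)methyl]acryloyloxy}-1-oxogermacr-7(11)-en-12,6-olide | C=C(CO[Si](C)(C)C(C)(C)C)C(=O)O[C@H]1C[C@@H](C)C(=O)CC[C@@](C)(O)[C@H](Br)[C@H]2OC(=O)C(COC(C)=O)=C12 | intermediate
22 | (4R,5S,6S,8S,10R)-13-acetoxy-4,5-epoxy-8-{2-[(tert-butyldimethylsilyloxy)methyl]acryloyloxy}-1-oxogermacr-7(11)-en-12,6-olide | C=C(CO[Si](C)(C)C(C)(C)C)C(=O)O[C@H]1C[C@@H](C)C(=O)CC[C@@]2(C)O[C@H]2[C@H]2OC(=O)C(COC(C)=O)=C12 | intermediate
23 | (4R,5S,6S,8S,10R)-13-acetoxy-4,5-epoxy-8-[2-(hydroxymethyl)acryloyloxy]-1-oxogermacr-7(11)-en-12,6-olide | C=C(CO)C(=O)O[C@H]1C[C@@H](C)C(=O)CC[C@@]2(C)O[C@H]2[C@H]2OC(=O)C(COC(C)=O)=C12 | target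

**Step count and risks**
Total steps: 14. Longest linear sequence: 10 steps (3, 4, 5, 6, 7, 8, 9, 12, 13, 14).

Steps most likely to fail:

1. Step 9. The ring closure may lose to intermolecular metathesis (oligomerisation) or stall because the folded conformer needed for a strained ten-membered ring is poorly populated. The fallback sets out from 15. Acid-catalysed ketalisation (MeOH, CH(OMe)3, PPTS) locks the C1 ketone and the C8 oxygen in the cyclic methyl ketal {(5R)-5-ethenyl-4-[(2S,4R)-5-methoxy-4-methyl-5-(3-methylbut-3-en-1-yl)oxolan-2-yl]-2-oxo-2,5-dihydrofuran-3-yl}methyl acetate F1. Ring-closing metathesis of this temporary ring then only has to close a nine-membered oxacycle inside a bicyclic frame, a closure known for 3,10-oxygen-bridged lactones of this family, and should give (4Z,6R,8S,10R)-13-acetoxy-1,8-epoxy-1-methoxygermacra-4,7(11)-dien-12,6-olide F2. Mild aqueous acid (PPTS, acetone/H2O) opens the ketal, and the route is rejoined at 16.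

2. Step 13. The bromonium ion may be opened from the wrong face (poor facial selectivity in the macrocycle) or captured by other internal nucleophiles. The fallback sets out from 16 and uses reagent control instead of substrate control. Shi epoxidation with the L-fructose-derived (ent) ketone, Oxone and K2CO3 buffer in MeCN/dimethoxymethane at 0 °C should, by the spiro transition-state model for the CH3/C6 trans pair, deliver oxygen to the Re,Re face and give (4R,5S,6S,8S,10R)-13-acetoxy-4,5-epoxy-8-hydroxy-1-oxogermacr-7(11)-en-12,6-olide F3. It is run on the free alcohol so that the base-sensitive acrylate is not exposed to the buffer. Steglich esterification of F3 with 19 (DCC, DMAP) then rejoins the route at 22.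

3. Step 6. Facial discrimination at the aldehyde by the chromium ligand may be insufficient, and the C–Br bond may be partly reduced. The fallback sets out from 5 and 12. A ligand-free Ni/Cr coupling (CrCl2, NiCl2 cat., DMSO) gives 13 together with its C8 epimer (5R)-3-bromo-5-ethenyl-4-[(1R,3R)-1-hydroxy-3,7-dimethyl-4-oxooct-7-en-1-yl]furan-2(5H)-one F4, and the two are separated. F4 is inverted by Mitsunobu esterification (4-nitrobenzoic acid, PPh3, DIAD, THF, 0 °C) to (1S,3R)-1-[(2R)-4-bromo-2-ethenyl-5-oxo-2,5-dihydrofuran-3-yl]-3,7-dimethyl-4-oxooct-7-en-1-yl 4-nitrobenzoate F5. Methanolysis (K2CO3, MeOH, −20 °C) returns 13.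

**Further compounds**
F1 | step 9 | {(5R)-5-ethenyl-4-[(2S,4R)-5-methoxy-4-methyl-5-(3-methylbut-3-en-1-yl)oxolan-2-yl]-2-oxo-2,5-dihydrofuran-3-yl}methyl acetate (C1 epimers) | C=C[C@H]1OC(=O)C(COC(C)=O)=C1[C@@H]1C[C@@H](C)C(CCC(C)=C)(OC)O1
F2 | step 9 | (4Z,6R,8S,10R)-13-acetoxy-1,8-epoxy-1-methoxygermacra-4,7(11)-dien-12,6-olide (C1 epimers) | COC12CC/C(C)=C\[C@H]3OC(=O)C(COC(C)=O)=C3[C@H](C[C@H]1C)O2
F3 | step 13 | (4R,5S,6S,8S,10R)-13-acetoxy-4,5-epoxy-8-hydroxy-1-oxogermacr-7(11)-en-12,6-olide | O[C@H]1C[C@@H](C)C(=O)CC[C@@]2(C)O[C@H]2[C@H]2OC(=O)C(COC(C)=O)=C12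
F4 | step 6 | (5R)-3-bromo-5-ethenyl-4-[(1R,3R)-1-hydroxy-3,7-dimethyl-4-oxooct-7-en-1-yl]furan-2(5H)-one | C=C[C@H]1OC(=O)C(Br)=C1[C@H](O)C[C@@H](C)C(=O)CCC(C)=C
F5 | step 6 | (1S,3R)-1-[(2R)-4-bromo-2-ethenyl-5-oxo-2,5-dihydrofuran-3-yl]-3,7-dimethyl-4-oxooct-7-en-1-yl 4-nitrobenzoate | C=C[C@H]1OC(=O)C(Br)=C1[C@@H](OC(=O)c1ccc(cc1)[N+](=O)[O-])C[C@@H](C)C(=O)CCC(C)=C
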